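**Plan**

1. Labels: ring 1 is the dihydrofuran O1–C2–C3–C3a–C7a of the upper benzofuran and ring B its benzene ring (Z-styryl on C4, OH on C6). Ring C is the aryl on C2, ring D the benzene ring of the lower dihydrobenzofuran (bonded to C3 through C5'), and rings E and F the aryls on C3' and C2'.
2. Enabling feature: ring B gives two adjacent carbons to ring 1 (C7a to O1, C3a to C3), and O1–C2–C3 with ring C on C2 and ring D on C3 is the skeleton of a trans-stilbene oxide. Ring 1 is therefore cut at O1–C7a and C3–C3a into a 3-bromobenzyne and a chiral trans-diaryl oxirane.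
3. Further cuts: C4–vinyl (Suzuki coupling with a Z-alkenylboronate), the oxirane back to an E-stilbene and its C5'–vinyl bond (Heck reaction), C2'–C3' of the lower dihydrofuran (carbene C–H insertion), then aryl–carbonyl and O–benzyl bonds.
4. Forward order: lower dihydrofuran with rings D, E, F; ring C by Heck reaction; oxirane; ring 1 together with ring B in one step; methyl ethers exchanged for pivalates while no stilbene is present; Z-styryl unit; deacylation.
5. Stereochemistry: C3' comes from the chiral dirhodium catalyst and C2' from acid equilibration to trans. C2 comes from the Shi epoxidation (its C–O bond is never broken), C3 from C2 when the zwitterion collapses (trans), and the Z-alkene from the boronate with retention.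
6. Design choices: the aryne carries bromine, made in one step from symmetrical 2,6-dibromo-4-methoxyphenol, so the precursor has no regiochemical question; the bromine directs the insertion and then serves as the coupling handle. Ring C carries a pivalate so that the oxirane opens only at the ring D carbon.

Key step: step 11

Assumption: Rh2(R-PTAD)4 is taken to deliver the (3R) centre in step 6; if its sense of induction is the opposite, Rh2(S-PTAD)4 is used and nothing else changes.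

**Route**

Step 1
Reactants: 1 2,6-dibromo-4-methoxyphenol
Product: 4 2-bromo-4-methoxy-6-(trimethylsilyl)phenyl trifluoromethanesulfonate, via (2,6-dibromo-4-methoxyphenoxy)trimethylsilane 2 (not isolated), via lithium 2-bromo-4-methoxy-6-(trimethylsilyl)phenolate 3 (not isolated)
Conditions: (Me3Si)2NH, THF, 70 °C, evaporate; n-BuLi (1.05 equiv), THF, −78 °C → rt; Tf2O, −78 °C → rt
Reagents that add atoms: hexamethyldisilazane, C[Si](C)(C)N[Si](C)(C)C; trifluoromethanesulfonic anhydride, O=S(=O)(OS(=O)(=O)C(F)(F)F)C(F)(F)F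
Why: O-silylation, bromine–lithium exchange at one of the two equivalent C–Br bonds, retro-Brook (1,3 O→C) silyl shift and O-triflation of the phenolate is the standard route to 2-silylaryl triflates, and the symmetry of 1 leaves only one possible product.

Step 2
Reactants: 5 5-bromo-2-hydroxy-3-methoxybenzaldehyde; 6 4-methoxybenzyl chloride
Product: 7 5-bromo-3-methoxy-2-[(4-methoxybenzyl)oxy]benzaldehyde
Conditions: K2CO3, KI (cat.), DMF, 60 °C
Reagents that add atoms: none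
Why: Williamson ether synthesis of the phenoxide with a benzylic chloride; the ether later supplies C2' and ring F.

Step 3
Reactants: 7 5-bromo-3-methoxy-2-[(4-methoxybenzyl)oxy]benzaldehyde; 8 1-bromo-3,5-dimethoxybenzene
Product: 10 (RS)-[5-bromo-3-methoxy-2-[(4-methoxybenzyl)oxy]phenyl](3,5-dimethoxyphenyl)methanol, via (3,5-dimethoxyphenyl)magnesium bromide 9 (not isolated)
Conditions: 8, Mg, THF, reflux; then 7, THF, 0 °C; aq. NH4Cl
Reagents that add atoms: none
Why: Grignard addition to the aldehyde, the aryl bromide of 7 being inert to an aryl Grignard reagent; the carbinol centre is removed in step 4, so it is made racemic.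

Step 4
Reactants: 10 (RS)-[5-bromo-3-methoxy-2-[(4-methoxybenzyl)oxy]phenyl](3,5-dimethoxyphenyl)methanol
Product: 11 [5-bromo-3-methoxy-2-[(4-methoxybenzyl)oxy]phenyl](3,5-dimethoxyphenyl)methanone
Conditions: MnO2 (excess), CH2Cl2, rt
Reagents that add atoms: none
Why: MnO2 oxidation of a doubly benzylic alcohol to the diaryl ketone.

Step 5
Reactants: 11 [5-bromo-3-methoxy-2-[(4-methoxybenzyl)oxy]phenyl](3,5-dimethoxyphenyl)methanone
Product: 12 [5-bromo-3-methoxy-2-[(4-methoxybenzyl)oxy]phenyl](3,5-dimethoxyphenyl)methanone hydrazone (E/Z mixture)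
Conditions: N2H4·H2O (10 equiv), AcOH (cat.), EtOH, 85 °C
Reagents that add atoms: hydrazine, NN
Why: Condensation of the diaryl ketone with excess hydrazine to the hydrazone; both geometric isomers lead to the same diazo compound.

Step 6
Reactants: 12 [5-bromo-3-methoxy-2-[(4-methoxybenzyl)oxy]phenyl](3,5-dimethoxyphenyl)methanone hydrazone
Product: 14 (2S,3R)-5-bromo-3-(3,5-dimethoxyphenyl)-7-methoxy-2-(4-methoxyphenyl)-2,3-dihydro-1-benzofuran, via [5-bromo-3-methoxy-2-[(4-methoxybenzyl)oxy]phenyl](3,5-dimethoxyphenyl)diazomethane 13 (not isolated)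
Conditions: MnO2, CH2Cl2, 0 °C, filter; Rh2(R-PTAD)4 (1 mol %), CH2Cl2, 0 °C → rt
Reagents that add atoms: none
Why: Dehydrogenation of the hydrazone to the diaryldiazomethane and dirhodium-catalysed intramolecular 1,5 C–H insertion of the donor/donor carbene into the 4-methoxybenzylic C–H bond closes the dihydrofuran (bond C2'–C3'); the chiral carboxylate ligands set C3' as R and the concerted insertion gives the cis (2S,3R) ring.

Step 7
Reactants: 14 (2S,3R)-5-bromo-3-(3,5-dimethoxyphenyl)-7-methoxy-2-(4-methoxyphenyl)-2,3-dihydro-1-benzofuran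
Product: 15 (2R,3R)-5-bromo-3-(3,5-dimethoxyphenyl)-7-methoxy-2-(4-methoxyphenyl)-2,3-dihydro-1-benzofuran
Conditions: BF3·OEt2 (0.5 equiv), CH2Cl2 (dilute), −20 → 0 °C
Reagents that add atoms: none
Why: Acid-promoted cis-to-trans equilibration of a 2-aryl-2,3-dihydrobenzofuran: the O1'–C2' bond ionises reversibly to a 4-methoxybenzylic cation and recloses to the more stable trans ring, so C3' (untouched) dictates the 2R configuration.

Step 8
Reactants: 16 4-vinylphenyl acetate (4-acetoxystyrene)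
Product: 18 4-vinylphenyl pivalate, via sodium 4-vinylphenolate 17 (not isolated)
Conditions: NaOH (2.1 equiv), H2O/THF, 0 °C; then t-BuCOCl, 0 °C → rt
Reagents that add atoms: pivaloyl chloride, CC(C)(C)C(Cl)=O
Why: Saponification of the aryl acetate and Schotten–Baumann acylation of the phenolate in one flask; the pivalate is chosen because it should survive the basic epoxidation of step 10.

Step 9
Reactants: 15 (2R,3R)-5-bromo-3-(3,5-dimethoxyphenyl)-7-methoxy-2-(4-methoxyphenyl)-2,3-dihydro-1-benzofuran; 18 4-vinylphenyl pivalate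
Product: 19 4-[(E)-2-[(2R,3R)-3-(3,5-dimethoxyphenyl)-7-methoxy-2-(4-methoxyphenyl)-2,3-dihydro-1-benzofuran-5-yl]ethenyl]phenyl pivalate
Conditions: Pd(OAc)2 (5 mol %), P(o-tol)3 (10 mol %), NaOAc, DMF, 110 °C
Reagents that add atoms: none
Why: Heck reaction of the aryl bromide with the styrene; syn insertion at the terminal carbon and syn β-hydride elimination should give the E-stilbene.

Step 10
Reactants: 19 4-[(E)-2-[(2R,3R)-3-(3,5-dimethoxyphenyl)-7-methoxy-2-(4-methoxyphenyl)-2,3-dihydro-1-benzofuran-5-yl]ethenyl]phenyl pivalate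
Product: 20 4-[(2R,3R)-3-[(2R,3R)-3-(3,5-dimethoxyphenyl)-7-methoxy-2-(4-methoxyphenyl)-2,3-dihydro-1-benzofuran-5-yl]oxiran-2-yl]phenyl pivalate
Conditions: D-fructose-derived Shi ketone (30 mol %), KHSO5 (as 2KHSO5·KHSO4·K2SO4), K2CO3, Bu4NHSO4, MeCN/CH2(OMe)2, aq. Na2B4O7 buffer (pH 10.5), 0 °C; Et3N-deactivated silica, used at once
Reagents that add atoms: potassium peroxymonosulfate, [K+].[O-]S(=O)(=O)OO
Why: Shi asymmetric epoxidation: the dioxirane of the D-fructose-derived ketone transfers oxygen to the E-alkene through the spiro transition state and sets both oxirane carbons as R by reagent control, as it does for trans-stilbene.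

Step 11
Reactants: 20 4-[(2R,3R)-3-[(2R,3R)-3-(3,5-dimethoxyphenyl)-7-methoxy-2-(4-methoxyphenyl)-2,3-dihydro-1-benzofuran-5-yl]oxiran-2-yl]phenyl pivalate; 4 2-bromo-4-methoxy-6-(trimethylsilyl)phenyl trifluoromethanesulfonate
Product: 22 4-[(2S,3S)-4-bromo-3-[(2R,3R)-3-(3,5-dimethoxyphenyl)-7-methoxy-2-(4-methoxyphenyl)-2,3-dihydro-1-benzofuran-5-yl]-6-methoxy-2,3-dihydro-1-benzofuran-2-yl]phenyl pivalate, via 3-bromo-5-methoxybenzyne 21 (not isolated)
Conditions: CsF (4 equiv), MeCN, rt, 4 (2 equiv) added slowly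
Reagents that add atoms: none
Why: Proposed new method: fluoride unmasks aryne 21, the oxirane oxygen of 20 adds to the aryne carbon remote from bromine (bond O1–C7a; the inductively withdrawing bromine polarises the aryne and leaves the carbanion at C3a next to it), the aryl oxonium opens at the ring D carbon to a 4-alkoxybenzylic cation (ring C is deactivated by its pivalate) and the aryl anion captures that cation (bond C3–C3a). The closest known reaction type is the σ-insertion of arynes into the benzylic C–O bond of terminal aryl epoxides to give 3-aryl-2,3-dihydrobenzofurans; an internal trans-diaryl epoxide with relay of configuration has not been shown. Ring 1 closes by collapse of the 1,5-zwitterion, a five-membered C–C closure of an aryl anion onto a benzylic cation, because backside displacement by the tethered anion is geometrically impossible. The new centre C3 is controlled by the intact C2 centre, the anion adding to the cation face anti to the C2 aryl group to give the trans (2S,3S) ring, while C2 keeps the configuration from step 10 because its C–O bond is never broken. The step needs aryne regioselectivity (the bromine at C3 of the aryne should outweigh the weak opposing pull of the methoxy group), oxirane regioselectivity (alkoxy-donor ring D against acyloxy ring C) and capture of the ortho-bromoaryl anion faster than bromide loss or proton transfer, which the cation held four atoms away should secure.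

Step 12
Reactants: 22 4-[(2S,3S)-4-bromo-3-[(2R,3R)-3-(3,5-dimethoxyphenyl)-7-methoxy-2-(4-methoxyphenyl)-2,3-dihydro-1-benzofuran-5-yl]-6-methoxy-2,3-dihydro-1-benzofuran-2-yl]phenyl pivalate
Product: 23 4-[(2S,3S)-4-bromo-3-[(2R,3R)-3-(3,5-dihydroxyphenyl)-7-hydroxy-2-(4-hydroxyphenyl)-2,3-dihydro-1-benzofuran-5-yl]-6-hydroxy-2,3-dihydro-1-benzofuran-2-yl]phenyl pivalate
Conditions: BBr3 (15 equiv), CH2Cl2, −78 → 0 °C; ice-water
Reagents that add atoms: none
Why: Lewis-acid cleavage of the five aryl methyl ethers with BBr3 is done before any stilbene is present; the C2–O bond of ring 1 is shielded by its electron-poor acyloxyaryl group, and the lower dihydrofuran, should it open at C2', recloses to the more stable trans ring.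

Step 13
Reactants: 23 4-[(2S,3S)-4-bromo-3-[(2R,3R)-3-(3,5-dihydroxyphenyl)-7-hydroxy-2-(4-hydroxyphenyl)-2,3-dihydro-1-benzofuran-5-yl]-6-hydroxy-2,3-dihydro-1-benzofuran-2-yl]phenyl pivalate
Product: 24 4-[(2S,3S)-4-bromo-6-(pivaloyloxy)-3-[(2R,3R)-3-[3,5-bis(pivaloyloxy)phenyl]-7-(pivaloyloxy)-2-[4-(pivaloyloxy)phenyl]-2,3-dihydro-1-benzofuran-5-yl]-2,3-dihydro-1-benzofuran-2-yl]phenyl pivalate
Conditions: t-BuCOCl (10 equiv), pyridine, DMAP (cat.), CH2Cl2, 0 °C → rt
Reagents that add atoms: pivaloyl chloride, CC(C)(C)C(Cl)=O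
Why: Exhaustive DMAP-catalysed O-acylation gives one uniform, base-cleavable protecting group that tolerates the cross-coupling and restores any ring C pivalate lost in step 12.

Step 14
Reactants: 25 4-ethynylphenol
Product: 26 4-ethynylphenyl pivalate
Conditions: t-BuCOCl, Et3N, CH2Cl2, 0 °C
Reagents that add atoms: pivaloyl chloride, CC(C)(C)C(Cl)=O
Why: O-acylation of the phenol; the terminal alkyne is untouched.

Step 15
Reactants: 26 4-ethynylphenyl pivalate
Product: 27 4-[(Z)-2-(4,4,5,5-tetramethyl-1,3,2-dioxaborolan-2-yl)ethenyl]phenyl pivalate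
Conditions: [Rh(cod)Cl]2 (1.5 mol %), P(i-Pr)3 (6 mol %), Et3N, pinacolborane, cyclohexane, rt
Reagents that add atoms: pinacolborane, CC1(C)OBOC1(C)C
Why: Rhodium-catalysed trans-hydroboration of a terminal alkyne, which runs through a rhodium vinylidene so that boron and the aryl group end up cis, giving the Z-alkenylboronate.

Step 16
Reactants: 24 4-[(2S,3S)-4-bromo-6-(pivaloyloxy)-3-[(2R,3R)-3-[3,5-bis(pivaloyloxy)phenyl]-7-(pivaloyloxy)-2-[4-(pivaloyloxy)phenyl]-2,3-dihydro-1-benzofuran-5-yl]-2,3-dihydro-1-benzofuran-2-yl]phenyl pivalate; 27 4-[(Z)-2-(4,4,5,5-tetramethyl-1,3,2-dioxaborolan-2-yl)ethenyl]phenyl pivalate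
Product: 28 4-[(Z)-2-[(2S,3S)-6-(pivaloyloxy)-2-[4-(pivaloyloxy)phenyl]-3-[(2R,3R)-3-[3,5-bis(pivaloyloxy)phenyl]-7-(pivaloyloxy)-2-[4-(pivaloyloxy)phenyl]-2,3-dihydro-1-benzofuran-5-yl]-2,3-dihydro-1-benzofuran-4-yl]ethenyl]phenyl pivalate
Conditions: Pd(OAc)2 (5 mol %), SPhos (10 mol %), K3PO4, THF/H2O (10:1), 50 °C
Reagents that add atoms: none
Why: Suzuki–Miyaura coupling: oxidative addition of zerovalent palladium at C4–Br, transmetalation and reductive elimination all proceed with retention at the alkenyl carbon, so the Z geometry of 27 should be carried into the stilbene.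

Step 17
Reactants: 28 4-[(Z)-2-[(2S,3S)-6-(pivaloyloxy)-2-[4-(pivaloyloxy)phenyl]-3-[(2R,3R)-3-[3,5-bis(pivaloyloxy)phenyl]-7-(pivaloyloxy)-2-[4-(pivaloyloxy)phenyl]-2,3-dihydro-1-benzofuran-5-yl]-2,3-dihydro-1-benzofuran-4-yl]ethenyl]phenyl pivalate
Product: 29 (2S,3S)-3-[(2R,3R)-3-(3,5-dihydroxyphenyl)-7-hydroxy-2-(4-hydroxyphenyl)-2,3-dihydro-1-benzofuran-5-yl]-4-[(Z)-2-(4-hydroxyphenyl)ethenyl]-2-(4-hydroxyphenyl)-2,3-dihydro-1-benzofuran-6-ol (CNP0172909.2)
Conditions: NaOMe (12 equiv), MeOH/THF (degassed), 0 °C → rt, Ar; then AcOH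
Reagents that add atoms: none
Why: Zemplén-type transesterification of the seven aryl pivalates under argon; no acid or Lewis acid meets the Z-stilbene or the two dihydrofurans, so no stereocentre or alkene geometry should change.

**Compound list**

1 | 2,6-dibromo-4-methoxyphenol | COc1cc(Br)c(O)c(Br)c1 | starting material
2 | (2,6-dibromo-4-methoxyphenoxy)trimethylsilane | COc1cc(Br)c(O[Si](C)(C)C)c(Br)c1 | intermediate (not isolated)
3 | lithium 2-bromo-4-methoxy-6-(trimethylsilyl)phenolate | [Li+].[O-]c1c(Br)cc(OC)cc1[Si](C)(C)C | intermediate (not isolated)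
4 | 2-bromo-4-methoxy-6-(trimethylsilyl)phenyl trifluoromethanesulfonate | COc1cc(Br)c(OS(=O)(=O)C(F)(F)F)c([Si](C)(C)C)c1 | intermediate
5 | 5-bromo-2-hydroxy-3-methoxybenzaldehyde | COc1cc(Br)cc(C=O)c1O | starting material
6 | 4-methoxybenzyl chloride | COc1ccc(CCl)cc1 | starting material
7 | 5-bromo-3-methoxy-2-[(4-methoxybenzyl)oxy]benzaldehyde | COc1ccc(COc2c(OC)cc(Br)cc2C=O)cc1 | intermediate
8 | 1-bromo-3,5-dimethoxybenzene | COc1cc(Br)cc(OC)c1 | starting material
9 | (3,5-dimethoxyphenyl)magnesium bromide | COc1cc([Mg]Br)cc(OC)c1 | intermediate (not isolated)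
10 | (RS)-[5-bromo-3-methoxy-2-[(4-methoxybenzyl)oxy]phenyl](3,5-dimethoxyphenyl)methanol | COc1ccc(COc2c(OC)cc(Br)cc2C(O)c2cc(OC)cc(OC)c2)cc1 | intermediate
11 | [5-bromo-3-methoxy-2-[(4-methoxybenzyl)oxy]phenyl](3,5-dimethoxyphenyl)methanone | COc1ccc(COc2c(OC)cc(Br)cc2C(=O)c2cc(OC)cc(OC)c2)cc1 | intermediate
12 | [5-bromo-3-methoxy-2-[(4-methoxybenzyl)oxy]phenyl](3,5-dimethoxyphenyl)methanone hydrazone | COc1ccc(COc2c(OC)cc(Br)cc2C(=NN)c2cc(OC)cc(OC)c2)cc1 | intermediate
13 | [5-bromo-3-methoxy-2-[(4-methoxybenzyl)oxy]phenyl](3,5-dimethoxyphenyl)diazomethane | COc1ccc(COc2c(OC)cc(Br)cc2C(=[N+]=[N-])c2cc(OC)cc(OC)c2)cc1 | intermediate (not isolated)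
14 | (2S,3R)-5-bromo-3-(3,5-dimethoxyphenyl)-7-methoxy-2-(4-methoxyphenyl)-2,3-dihydro-1-benzofuran | Brc1cc(OC)c2c(c1)[C@@H](c1cc(OC)cc(OC)c1)[C@@H](c1ccc(OC)cc1)O2 | intermediate
15 | (2R,3R)-5-bromo-3-(3,5-dimethoxyphenyl)-7-methoxy-2-(4-methoxyphenyl)-2,3-dihydro-1-benzofuran | Brc1cc(OC)c2c(c1)[C@@H](c1cc(OC)cc(OC)c1)[C@H](c1ccc(OC)cc1)O2 | intermediate
16 | 4-vinylphenyl acetate | CC(=O)Oc1ccc(C=C)cc1 | starting material
17 | sodium 4-vinylphenolate | [Na+].[O-]c1ccc(C=C)cc1 | intermediate (not isolated)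
18 | 4-vinylphenyl pivalate | CC(C)(C)C(=O)Oc1ccc(C=C)cc1 | intermediate
19 | 4-[(E)-2-[(2R,3R)-3-(3,5-dimethoxyphenyl)-7-methoxy-2-(4-methoxyphenyl)-2,3-dihydro-1-benzofuran-5-yl]ethenyl]phenyl pivalate | CC(C)(C)C(=O)Oc1ccc(/C=C/c2cc(OC)c3c(c2)[C@@H](c2cc(OC)cc(OC)c2)[C@H](c2ccc(OC)cc2)O3)cc1 | intermediate
20 | 4-[(2R,3R)-3-[(2R,3R)-3-(3,5-dimethoxyphenyl)-7-methoxy-2-(4-methoxyphenyl)-2,3-dihydro-1-benzofuran-5-yl]oxiran-2-yl]phenyl pivalate | CC(C)(C)C(=O)Oc1ccc(cc1)[C@H]1O[C@@H]1c1cc(OC)c2c(c1)[C@@H](c1cc(OC)cc(OC)c1)[C@H](c1ccc(OC)cc1)O2 | intermediate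
21 | 3-bromo-5-methoxybenzyne | COC1=CC#CC(Br)=C1 | intermediate (not isolated)
22 | 4-[(2S,3S)-4-bromo-3-[(2R,3R)-3-(3,5-dimethoxyphenyl)-7-methoxy-2-(4-methoxyphenyl)-2,3-dihydro-1-benzofuran-5-yl]-6-methoxy-2,3-dihydro-1-benzofuran-2-yl]phenyl pivalate | Brc1cc(OC)cc2c1[C@H](c1cc(OC)c3c(c1)[C@@H](c1cc(OC)cc(OC)c1)[C@H](c1ccc(OC)cc1)O3)[C@@H](c1ccc(OC(=O)C(C)(C)C)cc1)O2 | intermediate
23 | 4-[(2S,3S)-4-bromo-3-[(2R,3R)-3-(3,5-dihydroxyphenyl)-7-hydroxy-2-(4-hydroxyphenyl)-2,3-dihydro-1-benzofuran-5-yl]-6-hydroxy-2,3-dihydro-1-benzofuran-2-yl]phenyl pivalate | Brc1cc(O)cc2c1[C@H](c1cc(O)c3c(c1)[C@@H](c1cc(O)cc(O)c1)[C@H](c1ccc(O)cc1)O3)[C@@H](c1ccc(OC(=O)C(C)(C)C)cc1)O2 | intermediate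
24 | 4-[(2S,3S)-4-bromo-6-(pivaloyloxy)-3-[(2R,3R)-3-[3,5-bis(pivaloyloxy)phenyl]-7-(pivaloyloxy)-2-[4-(pivaloyloxy)phenyl]-2,3-dihydro-1-benzofuran-5-yl]-2,3-dihydro-1-benzofuran-2-yl]phenyl pivalate | Brc1cc(OC(=O)C(C)(C)C)cc2c1[C@H](c1cc(OC(=O)C(C)(C)C)c3c(c1)[C@@H](c1cc(OC(=O)C(C)(C)C)cc(OC(=O)C(C)(C)C)c1)[C@H](c1ccc(OC(=O)C(C)(C)C)cc1)O3)[C@@H](c1ccc(OC(=O)C(C)(C)C)cc1)O2 | intermediate
25 | 4-ethynylphenol | C#Cc1ccc(O)cc1 | starting material
26 | 4-ethynylphenyl pivalate | CC(C)(C)C(=O)Oc1ccc(C#C)cc1 | intermediate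
27 | 4-[(Z)-2-(4,4,5,5-tetramethyl-1,3,2-dioxaborolan-2-yl)ethenyl]phenyl pivalate | CC(C)(C)C(=O)Oc1ccc(/C=C\B2OC(C)(C)C(C)(C)O2)cc1 | intermediate
28 | 4-[(Z)-2-[(2S,3S)-6-(pivaloyloxy)-2-[4-(pivaloyloxy)phenyl]-3-[(2R,3R)-3-[3,5-bis(pivaloyloxy)phenyl]-7-(pivaloyloxy)-2-[4-(pivaloyloxy)phenyl]-2,3-dihydro-1-benzofuran-5-yl]-2,3-dihydro-1-benzofuran-4-yl]ethenyl]phenyl pivalate | CC(C)(C)C(=O)Oc1ccc(/C=C\c2cc(OC(=O)C(C)(C)C)cc3c2[C@H](c2cc(OC(=O)C(C)(C)C)c4c(c2)[C@@H](c2cc(OC(=O)C(C)(C)C)cc(OC(=O)C(C)(C)C)c2)[C@H](c2ccc(OC(=O)C(C)(C)C)cc2)O4)[C@@H](c2ccc(OC(=O)C(C)(C)C)cc2)O3)cc1 | intermediate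
29 | (2S,3S)-3-[(2R,3R)-3-(3,5-dihydroxyphenyl)-7-hydroxy-2-(4-hydroxyphenyl)-2,3-dihydro-1-benzofuran-5-yl]-4-[(Z)-2-(4-hydroxyphenyl)ethenyl]-2-(4-hydroxyphenyl)-2,3-dihydro-1-benzofuran-6-ol | Oc1ccc(/C=C\c2cc(O)cc3c2[C@H](c2cc(O)c4c(c2)[C@@H](c2cc(O)cc(O)c2)[C@H](c2ccc(O)cc2)O4)[C@@H](c2ccc(O)cc2)O3)cc1 | target

**Count**

Total: 17 steps. Longest linear sequence: 13 steps (5 → 29 through steps 2–7, 9–13, 16 and 17).

**Steps most likely to fail**

Step 11 (new method). The ortho-bromoaryl anion may be lost before C–C bond formation, by proton transfer from MeCN or from C2–H (giving an aryl enol ether) or by expulsion of bromide. The oxirane oxygen may also add to the wrong aryne carbon, or the zwitterion may close to the cis ring. The fallback builds ring 1 in two known operations with one inversion at each carbon, which gives the same (2S,3S) ring that the insertion reaches by double retention. It sets out from 19. Shi epoxidation with the enantiomeric ketone (prepared from L-sorbose) would give the antipodal (2S,3S)-oxirane F1. Friedel–Crafts alkylation of 5-bromoresorcinol (Oc1cc(O)cc(Br)c1) by F1 in (CF3)2CHOH at 0 °C should open the oxirane at the ring D carbon, anti to the oxygen. The arene should react at a carbon between OH and Br (para to the other OH; the two such carbons are equivalent), giving the (1R,2S)-triarylethanol F2. Mitsunobu cyclisation (PPh3, DIAD, THF, 0 °C) then lets the ortho phenol displace the activated secondary alcohol with inversion, giving the 6-hydroxy-(2S,3S)-dihydrobenzofuran F3. Any adduct from attack between the two hydroxyl groups, or from a stepwise opening (which would end as the cis ring), would be removed by chromatography at this stage. BBr3 under the conditions of step 12 cleaves the four methyl ethers of F3 and rejoins the route at 23.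

Step 12. On the large substrate the Lewis acid may open the lower dihydrofuran at its 4-methoxybenzylic C2'–O bond and the cation may alkylate an electron-rich ring instead of reclosing, or cleavage of five ethers may stall. The fallback moves the demethylation to the small fragment, where the opened ring can only reclose to trans, and carries pivalates through the fragment coupling. It sets out from 15. BBr3 would give the (2R,3R)-tetraphenol bromide F4, and pivaloyl chloride/pyridine its tetrapivalate F5. F5 is taken through the Heck reaction with 18 (E-stilbene pentapivalate F6), the Shi epoxidation ((2R,3R)-oxirane pentapivalate F7) and the aryne insertion with 4 (6-methoxy insertion product F8) under the conditions of steps 9, 10 and 11. Only the ring B methyl ether then remains. BBr3 would cleave it on a substrate whose two benzylic C–O bonds both carry acyloxyaryl groups and cannot ionise easily, giving the 6-hydroxy pentapivalate F9. Pivaloylation of F9 rejoins the route at 24.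

Step 16. Oxidative addition at C4–Br, which is flanked by the C3 substituent, may be slow; 27 may protodeboronate; the alkene may isomerise from Z to E through palladium hydride addition and elimination. The fallback fixes the geometry by syn delivery of hydrogen to an alkyne instead of by a stereoretentive coupling. It sets out from 24 and 26. Sonogashira coupling (Pd(PPh3)2Cl2, CuI, Et3N, THF, 60 °C) would give the diarylalkyne heptapivalate F10. Semi-hydrogenation of F10 with H2 over Pd/CaCO3 poisoned with Pb(OAc)2 and quinoline (Lindlar catalyst) rejoins the route at 28.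

**Further compounds**

F1 | step 11 | 4-[(2S,3S)-3-[(2R,3R)-3-(3,5-dimethoxyphenyl)-7-methoxy-2-(4-methoxyphenyl)-2,3-dihydro-1-benzofuran-5-yl]oxiran-2-yl]phenyl pivalate | CC(C)(C)C(=O)Oc1ccc(cc1)[C@@H]1O[C@H]1c1cc(OC)c2c(c1)[C@@H](c1cc(OC)cc(OC)c1)[C@H](c1ccc(OC)cc1)O2
F2 | step 11 | 4-[(1R,2S)-2-(2-bromo-4,6-dihydroxyphenyl)-2-[(2R,3R)-3-(3,5-dimethoxyphenyl)-7-methoxy-2-(4-methoxyphenyl)-2,3-dihydro-1-benzofuran-5-yl]-1-hydroxyethyl]phenyl pivalate | CC(C)(C)C(=O)Oc1ccc(cc1)[C@H](O)[C@H](c1c(O)cc(O)cc1Br)c1cc(OC)c2c(c1)[C@@H](c1cc(OC)cc(OC)c1)[C@H](c1ccc(OC)cc1)O2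
F3 | step 11 | 4-[(2S,3S)-4-bromo-3-[(2R,3R)-3-(3,5-dimethoxyphenyl)-7-methoxy-2-(4-methoxyphenyl)-2,3-dihydro-1-benzofuran-5-yl]-6-hydroxy-2,3-dihydro-1-benzofuran-2-yl]phenyl pivalate | Brc1cc(O)cc2c1[C@H](c1cc(OC)c3c(c1)[C@@H](c1cc(OC)cc(OC)c1)[C@H](c1ccc(OC)cc1)O3)[C@@H](c1ccc(OC(=O)C(C)(C)C)cc1)O2
F4 | step 12 | (2R,3R)-5-bromo-3-(3,5-dihydroxyphenyl)-2-(4-hydroxyphenyl)-2,3-dihydro-1-benzofuran-7-ol | Brc1cc(O)c2c(c1)[C@@H](c1cc(O)cc(O)c1)[C@H](c1ccc(O)cc1)O2
F5 | step 12 | (2R,3R)-5-bromo-3-[3,5-bis(pivaloyloxy)phenyl]-2-[4-(pivaloyloxy)phenyl]-2,3-dihydro-1-benzofuran-7-yl pivalate | Brc1cc(OC(=O)C(C)(C)C)c2c(c1)[C@@H](c1cc(OC(=O)C(C)(C)C)cc(OC(=O)C(C)(C)C)c1)[C@H](c1ccc(OC(=O)C(C)(C)C)cc1)O2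
F6 | step 12 | 4-[(E)-2-[(2R,3R)-3-[3,5-bis(pivaloyloxy)phenyl]-7-(pivaloyloxy)-2-[4-(pivaloyloxy)phenyl]-2,3-dihydro-1-benzofuran-5-yl]ethenyl]phenyl pivalate | CC(C)(C)C(=O)Oc1ccc(/C=C/c2cc(OC(=O)C(C)(C)C)c3c(c2)[C@@H](c2cc(OC(=O)C(C)(C)C)cc(OC(=O)C(C)(C)C)c2)[C@H](c2ccc(OC(=O)C(C)(C)C)cc2)O3)cc1
F7 | step 12 | 4-[(2R,3R)-3-[(2R,3R)-3-[3,5-bis(pivaloyloxy)phenyl]-7-(pivaloyloxy)-2-[4-(pivaloyloxy)phenyl]-2,3-dihydro-1-benzofuran-5-yl]oxiran-2-yl]phenyl pivalate | CC(C)(C)C(=O)Oc1ccc(cc1)[C@H]1O[C@@H]1c1cc(OC(=O)C(C)(C)C)c2c(c1)[C@@H](c1cc(OC(=O)C(C)(C)C)cc(OC(=O)C(C)(C)C)c1)[C@H](c1ccc(OC(=O)C(C)(C)C)cc1)O2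
F8 | step 12 | 4-[(2S,3S)-4-bromo-6-methoxy-3-[(2R,3R)-3-[3,5-bis(pivaloyloxy)phenyl]-7-(pivaloyloxy)-2-[4-(pivaloyloxy)phenyl]-2,3-dihydro-1-benzofuran-5-yl]-2,3-dihydro-1-benzofuran-2-yl]phenyl pivalate | Brc1cc(OC)cc2c1[C@H](c1cc(OC(=O)C(C)(C)C)c3c(c1)[C@@H](c1cc(OC(=O)C(C)(C)C)cc(OC(=O)C(C)(C)C)c1)[C@H](c1ccc(OC(=O)C(C)(C)C)cc1)O3)[C@@H](c1ccc(OC(=O)C(C)(C)C)cc1)O2
F9 | step 12 | 4-[(2S,3S)-4-bromo-6-hydroxy-3-[(2R,3R)-3-[3,5-bis(pivaloyloxy)phenyl]-7-(pivaloyloxy)-2-[4-(pivaloyloxy)phenyl]-2,3-dihydro-1-benzofuran-5-yl]-2,3-dihydro-1-benzofuran-2-yl]phenyl pivalate | Brc1cc(O)cc2c1[C@H](c1cc(OC(=O)C(C)(C)C)c3c(c1)[C@@H](c1cc(OC(=O)C(C)(C)C)cc(OC(=O)C(C)(C)C)c1)[C@H](c1ccc(OC(=O)C(C)(C)C)cc1)O3)[C@@H](c1ccc(OC(=O)C(C)(C)C)cc1)O2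
F10 | step 16 | 4-[2-[(2S,3S)-6-(pivaloyloxy)-2-[4-(pivaloyloxy)phenyl]-3-[(2R,3R)-3-[3,5-bis(pivaloyloxy)phenyl]-7-(pivaloyloxy)-2-[4-(pivaloyloxy)phenyl]-2,3-dihydro-1-benzofuran-5-yl]-2,3-dihydro-1-benzofuran-4-yl]ethynyl]phenyl pivalate | CC(C)(C)C(=O)Oc1ccc(C#Cc2cc(OC(=O)C(C)(C)C)cc3c2[C@H](c2cc(OC(=O)C(C)(C)C)c4c(c2)[C@@H](c2cc(OC(=O)C(C)(C)C)cc(OC(=O)C(C)(C)C)c2)[C@H](c2ccc(OC(=O)C(C)(C)C)cc2)O4)[C@@H](c2ccc(OC(=O)C(C)(C)C)cc2)O3)cc1
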